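**Plan**
- Retrosynthesis: remove three MOM ethers; cut C2–C1' (ring C to ring B) to give a 2-unsubstituted chromone and an arylboronic acid; cut C8–CH2 of the prenyl group back to a 5-O-prenyl ether; cut O1–C2 and C2–C3 back to 2',6'-dihydroxy-4'-methoxyacetophenone and a one-carbon unit.
- Forward: ring A is bought. Ring C is closed first as the 4H-chromen-4-one; the diphenol is symmetric, so there is no regiochemical question. The prenyl group is then moved from O5 to C8 (para-Claisen–Cope), and ring B is attached in the penultimate step.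
- Enabling feature: in the chromone, C2 is the β-carbon of the enone O1–C2=C3–C4=O of ring C. This flat, prochiral carbon is both the future stereocentre and the attachment point of ring B, and an aryl–rhodium species can add across C2=C3.
- Stereochemistry: the single stereocentre (2S) is set by catalyst control (chiral diene–Rh) as the C2–aryl bond forms; C2 sees no strongly basic conditions afterwards.

Key step: step 7

Remark on the chemistry: the sense of induction of the diene ligand is taken from its behaviour with simple cyclic enones, so the (S,S)-ligand is chosen for (2S). The antipodal ligand is equally accessible and would be used if the sense proved opposite.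

**Step 1**
Reactants: 1 1-(2,6-dihydroxy-4-methoxyphenyl)ethan-1-one; 2 N,N-dimethylformamide dimethyl acetal
Product: 4 5-hydroxy-7-methoxy-4H-chromen-4-one, via enaminone 3 (not isolated)
Conditions: DMF-DMA, toluene, 90 °C; then conc. HCl, CH2Cl2, 40 °C
Reagents that add atoms: 2 N,N-dimethylformamide dimethyl acetal, COC(OC)N(C)C
Why: Condensation of the acetyl methyl group with the amide acetal should give the enaminone (enaminone route to chromones), and acid should then drive O-addition and loss of dimethylamine; the two ortho hydroxyls are equivalent, so only one chromone can form and no stereocentre arises.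

**Step 2**
Reactants: 4 5-hydroxy-7-methoxy-4H-chromen-4-one; 5 1-bromo-3-methylbut-2-ene (prenyl bromide)
Product: 6 7-methoxy-5-[(3-methylbut-2-en-1-yl)oxy]-4H-chromen-4-one
Conditions: K2CO3, DMF, 60 °C
Reagents that add atoms: 5 1-bromo-3-methylbut-2-ene, CC(C)=CCBr
Why: Williamson ether synthesis (SN2) of the 5-phenoxide with a primary allylic bromide in a polar aprotic solvent should favour O- over C-alkylation; no stereocentre is formed.

**Step 3**
Reactants: 6 7-methoxy-5-[(3-methylbut-2-en-1-yl)oxy]-4H-chromen-4-one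
Product: 9 5-hydroxy-7-methoxy-8-(3-methylbut-2-en-1-yl)-4H-chromen-4-one, via C6 ortho-dienone 7 (not isolated), via C8 para-dienone 8 (not isolated)
Conditions: Eu(fod)3 (10 mol %), NaHCO3, PhCl, 85 °C
Reagents that add atoms: none
Why: Europium(III)-catalysed aromatic para-Claisen–Cope rearrangement: a [3,3] shift from O5 to C6 should give the 1,1-dimethylallyl dienone, a Cope [3,3] shift then carries the group to C8 (the only position para to O5) as the linear prenyl group, and enolisation restores ring A; no stereocentre remains.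

**Step 4**
Reactants: 9 5-hydroxy-7-methoxy-8-(3-methylbut-2-en-1-yl)-4H-chromen-4-one; 10 chloromethyl methyl ether (MOMCl)
Product: 11 7-methoxy-5-(methoxymethoxy)-8-(3-methylbut-2-en-1-yl)-4H-chromen-4-one
Conditions: NaH, MOMCl, DMF, 0 °C to rt
Reagents that add atoms: 10 chloromethyl methyl ether, COCCl
Why: MOM ether formation by alkylation of the sodium phenoxide; full deprotonation with NaH overcomes the hydrogen bond of the 5-OH to the C4 carbonyl, and no stereocentre is involved.

**Step 5**
Reactants: 12 4-bromobenzene-1,2-diol (4-bromocatechol); 10 chloromethyl methyl ether (MOMCl)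
Product: 13 4-bromo-1,2-bis(methoxymethoxy)benzene
Conditions: NaH (2.5 equiv), MOMCl (2.5 equiv), DMF, 0 °C to rt
Reagents that add atoms: 10 chloromethyl methyl ether, COCCl
Why: Double MOM ether formation on the catechol dianion, a routine phenol protection; no stereocentre.

**Step 6**
Reactants: 13 4-bromo-1,2-bis(methoxymethoxy)benzene; 14 triisopropyl borate
Product: 17 [3,4-bis(methoxymethoxy)phenyl]boronic acid, via aryllithium 15 (not isolated), via lithium aryl(triisopropoxy)borate 16 (not isolated)
Conditions: n-BuLi added to 13 and B(OiPr)3, THF, −78 °C to rt; then sat. aq. NH4Cl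
Reagents that add atoms: 14 triisopropyl borate, CC(C)OB(OC(C)C)OC(C)C; water, O
Why: Bromine–lithium exchange should outrun ortho-lithiation next to the MOM ethers at −78 °C, the aryllithium is trapped at once by the borate (borylation of an aryllithium), and near-neutral hydrolysis should give the boronic acid with both acetals intact.

**Step 7**
Reactants: 11 7-methoxy-5-(methoxymethoxy)-8-(3-methylbut-2-en-1-yl)-4H-chromen-4-one; 17 [3,4-bis(methoxymethoxy)phenyl]boronic acid
Product: 18 (2S)-2-[3,4-bis(methoxymethoxy)phenyl]-7-methoxy-5-(methoxymethoxy)-8-(3-methylbut-2-en-1-yl)-2,3-dihydro-4H-chromen-4-one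
Conditions: [RhCl(C2H4)2]2 (2.5 mol %), (S,S)-Ph-bod* [(1S,4S)-2,5-diphenylbicyclo[2.2.2]octa-2,5-diene] (5.5 mol %), 17 (2 equiv), aq. K3PO4 (20 mol %), dioxane/H2O 10:1, 40 °C
Reagents that add atoms: none
Why: The Rh(I)–hydroxide/diene complex takes the aryl group from boron by transmetalation, the aryl–rhodium species binds the C2=C3 bond of ring C and inserts it so that the aryl group goes to C2 and rhodium to C3 (an oxa-π-allyl enolate over C3–C4–O), and water protonates the enolate and returns Rh–OH. The closest known reaction type is the Hayashi–Miyaura rhodium-catalysed asymmetric 1,4-addition of arylboronic acids to 4H-chromen-4-ones, which gives flavanones directly. No ring is closed, since ring C is already in place; the step only turns C2 from sp2 into sp3. The new stereocentre at C2 is under catalyst control: the C2-symmetric diene leaves one enantioface of C2=C3 open, and the (S,S)-ligand is expected to deliver the aryl group to the Re face of C2, which corresponds to (2S). The step needs chemoselectivity for the conjugated C2=C3 bond over the isolated trisubstituted prenyl alkene, which the substrate secures because only the enone double bond is polarised and unhindered enough to insert into aryl–rhodium; it also needs the product not to open by retro-oxa-Michael reaction to the chalcone, which is secured by the low base loading, fast protonation of the enolate in the aqueous medium and the absence of free phenols (all three are MOM ethers).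

**Step 8**
Reactants: 18 (2S)-2-[3,4-bis(methoxymethoxy)phenyl]-7-methoxy-5-(methoxymethoxy)-8-(3-methylbut-2-en-1-yl)-2,3-dihydro-4H-chromen-4-one
Product: 19 (2S)-2-(3,4-dihydroxyphenyl)-5-hydroxy-7-methoxy-8-(3-methylbut-2-en-1-yl)-2,3-dihydro-4H-chromen-4-one
Conditions: 3 M aq. HCl, MeOH, 25–40 °C
Reagents that add atoms: none
Why: Acid-catalysed acetal exchange (MOM cleavage) with methanol should free all three phenols; the prenyl group has no free ortho hydroxyl with which to cyclise, and C2 is not epimerised under mild acid, so the (2S) centre should be kept.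

**Compound list**
1 | 1-(2,6-dihydroxy-4-methoxyphenyl)ethan-1-one (2',6'-dihydroxy-4'-methoxyacetophenone) | CC(=O)c1c(O)cc(OC)cc1O | starting material
2 | N,N-dimethylformamide dimethyl acetal | COC(OC)N(C)C | starting material
3 | (E)-1-(2,6-dihydroxy-4-methoxyphenyl)-3-(dimethylamino)prop-2-en-1-one | CN(C)/C=C/C(=O)c1c(O)cc(OC)cc1O | intermediate
4 | 5-hydroxy-7-methoxy-4H-chromen-4-one | O=c1ccoc2cc(OC)cc(O)c12 | intermediate
5 | 1-bromo-3-methylbut-2-ene (prenyl bromide) | CC(C)=CCBr | starting material
6 | 7-methoxy-5-[(3-methylbut-2-en-1-yl)oxy]-4H-chromen-4-one | O=c1ccoc2cc(OC)cc(OCC=C(C)C)c12 | intermediate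
7 | 7-methoxy-6-(2-methylbut-3-en-2-yl)-4H-chromene-4,5(6H)-dione (racemic ortho-dienone) | O=C1C=COC2=C1C(=O)C(C(C)(C)C=C)C(OC)=C2 | intermediate
8 | 7-methoxy-8-(3-methylbut-2-en-1-yl)-4H-chromene-4,5(8H)-dione (racemic para-dienone) | O=C1C=COC2=C1C(=O)C=C(OC)C2CC=C(C)C | intermediate
9 | 5-hydroxy-7-methoxy-8-(3-methylbut-2-en-1-yl)-4H-chromen-4-one | O=c1ccoc2c(CC=C(C)C)c(OC)cc(O)c12 | intermediate
10 | chloromethyl methyl ether (MOMCl) | COCCl | starting material
11 | 7-methoxy-5-(methoxymethoxy)-8-(3-methylbut-2-en-1-yl)-4H-chromen-4-one | O=c1ccoc2c(CC=C(C)C)c(OC)cc(OCOC)c12 | intermediate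
12 | 4-bromobenzene-1,2-diol (4-bromocatechol) | Oc1ccc(Br)cc1O | starting material
13 | 4-bromo-1,2-bis(methoxymethoxy)benzene | COCOc1ccc(Br)cc1OCOC | intermediate
14 | triisopropyl borate | CC(C)OB(OC(C)C)OC(C)C | starting material
15 | [3,4-bis(methoxymethoxy)phenyl]lithium | [Li]c1ccc(OCOC)c(OCOC)c1 | intermediate
16 | lithium [3,4-bis(methoxymethoxy)phenyl]tri(propan-2-yloxy)borate | [Li+].CC(C)O[B-](OC(C)C)(OC(C)C)c1ccc(OCOC)c(OCOC)c1 | intermediate
17 | [3,4-bis(methoxymethoxy)phenyl]boronic acid | OB(O)c1ccc(OCOC)c(OCOC)c1 | intermediate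
18 | (2S)-2-[3,4-bis(methoxymethoxy)phenyl]-7-methoxy-5-(methoxymethoxy)-8-(3-methylbut-2-en-1-yl)-2,3-dihydro-4H-chromen-4-one | COc1cc(OCOC)c2c(c1CC=C(C)C)O[C@H](c1ccc(OCOC)c(OCOC)c1)CC2=O | intermediate
19 | (2S)-2-(3,4-dihydroxyphenyl)-5-hydroxy-7-methoxy-8-(3-methylbut-2-en-1-yl)-2,3-dihydro-4H-chromen-4-one | COc1cc(O)c2c(c1CC=C(C)C)O[C@H](c1ccc(O)c(O)c1)CC2=O | target

**Step count**
Total: 8 steps. Longest linear sequence: 6 steps (steps 1, 2, 3, 4, 7, 8); the boronic acid branch (steps 5, 6) joins at step 7.

**Steps most likely to fail**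

Step 7. The electron-rich, doubly O-donor-substituted chromone may insert slowly, so that protodeboronation of the boronic acid wins. The rhodium enolate or the product may also open to the chalcone under the aqueous base, with loss of enantiopurity, or the peri 5-O-MOM group may lower facial discrimination. The fallback sets out from 13 and 11 and comes back to the route at 18. Compound 13 is converted with magnesium in THF into [3,4-bis(methoxymethoxy)phenyl]magnesium bromide F1. This is added to 11 at −78 to −30 °C with CuBr·SMe2 (10 mol %) and TMSCl, a copper-catalysed, silyl-accelerated conjugate addition that traps the adduct as the racemic {[2-[3,4-bis(methoxymethoxy)phenyl]-7-methoxy-5-(methoxymethoxy)-8-(3-methylbut-2-en-1-yl)-2H-chromen-4-yl]oxy}trimethylsilane F2. Mild aqueous hydrolysis (aq. NH4Cl) should give racemic 2-[3,4-bis(methoxymethoxy)phenyl]-7-methoxy-5-(methoxymethoxy)-8-(3-methylbut-2-en-1-yl)-2,3-dihydro-4H-chromen-4-one F3. Preparative HPLC on a polysaccharide chiral stationary phase then separates 18 from its mirror image, (2R)-2-[3,4-bis(methoxymethoxy)phenyl]-7-methoxy-5-(methoxymethoxy)-8-(3-methylbut-2-en-1-yl)-2,3-dihydro-4H-chromen-4-one F4, which is set aside.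

Step 3. The rearrangement may stop after the first [3,3] shift, with enolisation at C6 giving the 6-(1,1-dimethylallyl) isomer, or the Lewis acid may ionise the allylic ether and cause loss of the prenyl group. The fallback sets out from 4 and comes back to the route at 11, replacing steps 2 to 4. Compound 4 is protected (NaH, MOMCl, DMF) as 7-methoxy-5-(methoxymethoxy)-4H-chromen-4-one F5. Electrophilic iodination with NIS in DMF, directed to C8 by the 5,7-dialkoxy pattern, should give 8-iodo-7-methoxy-5-(methoxymethoxy)-4H-chromen-4-one F6. Suzuki–Miyaura coupling of F6 with commercial prenylboronic acid pinacol ester, under ligand-controlled α-selective conditions for allylboronates (Pd/bulky biarylphosphine, K3PO4, THF/H2O), should then give 11.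

Step 8. The acid needed for the two ordinary aryl MOM ethers may add HCl or methanol across the prenyl alkene, or may erode the C2 configuration through reversible acid-catalysed opening of ring C. The fallback replaces the acetal protecting groups by silyl ethers that come off with fluoride; it sets out from 12 and 9 and comes back to the route at 19. Compound 12 is silylated (TBSCl, imidazole, DMF) to 4-bromo-1,2-bis[(tert-butyldimethylsilyl)oxy]benzene F7. Miyaura borylation (B2pin2, Pd(dppf)Cl2, KOAc, dioxane, 80 °C) gives 2-{3,4-bis[(tert-butyldimethylsilyl)oxy]phenyl}-4,4,5,5-tetramethyl-1,3,2-dioxaborolane F8. Compound 9 is silylated (TBSOTf, 2,6-lutidine, CH2Cl2) to 5-[(tert-butyldimethylsilyl)oxy]-7-methoxy-8-(3-methylbut-2-en-1-yl)-4H-chromen-4-one F9. The rhodium/(S,S)-diene 1,4-addition of step 7, applied to F9 and F8, should give (2S)-2-{3,4-bis[(tert-butyldimethylsilyl)oxy]phenyl}-5-[(tert-butyldimethylsilyl)oxy]-7-methoxy-8-(3-methylbut-2-en-1-yl)-2,3-dihydro-4H-chromen-4-one F10. Et3N·3HF in THF at 0 °C to rt then frees the three phenols to give 19.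

**Further compounds**
F1 | step 7 | [3,4-bis(methoxymethoxy)phenyl]magnesium bromide | COCOc1ccc([Mg]Br)cc1OCOC
F2 | step 7 | {[2-[3,4-bis(methoxymethoxy)phenyl]-7-methoxy-5-(methoxymethoxy)-8-(3-methylbut-2-en-1-yl)-2H-chromen-4-yl]oxy}trimethylsilane (racemic) | C[Si](C)(C)OC1=CC(c2ccc(OCOC)c(OCOC)c2)Oc2c(CC=C(C)C)c(OC)cc(OCOC)c21
F3 | step 7 | 2-[3,4-bis(methoxymethoxy)phenyl]-7-methoxy-5-(methoxymethoxy)-8-(3-methylbut-2-en-1-yl)-2,3-dihydro-4H-chromen-4-one (racemic) | COc1cc(OCOC)c2c(c1CC=C(C)C)OC(c1ccc(OCOC)c(OCOC)c1)CC2=O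
F4 | step 7 | (2R)-2-[3,4-bis(methoxymethoxy)phenyl]-7-methoxy-5-(methoxymethoxy)-8-(3-methylbut-2-en-1-yl)-2,3-dihydro-4H-chromen-4-one | COc1cc(OCOC)c2c(c1CC=C(C)C)O[C@@H](c1ccc(OCOC)c(OCOC)c1)CC2=O
F5 | step 3 | 7-methoxy-5-(methoxymethoxy)-4H-chromen-4-one | O=c1ccoc2cc(OC)cc(OCOC)c12
F6 | step 3 | 8-iodo-7-methoxy-5-(methoxymethoxy)-4H-chromen-4-one | O=c1ccoc2c(I)c(OC)cc(OCOC)c12
F7 | step 8 | 4-bromo-1,2-bis[(tert-butyldimethylsilyl)oxy]benzene | CC(C)(C)[Si](C)(C)Oc1ccc(Br)cc1O[Si](C)(C)C(C)(C)C
F8 | step 8 | 2-{3,4-bis[(tert-butyldimethylsilyl)oxy]phenyl}-4,4,5,5-tetramethyl-1,3,2-dioxaborolane | CC(C)(C)[Si](C)(C)Oc1ccc(B2OC(C)(C)C(C)(C)O2)cc1O[Si](C)(C)C(C)(C)C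
F9 | step 8 | 5-[(tert-butyldimethylsilyl)oxy]-7-methoxy-8-(3-methylbut-2-en-1-yl)-4H-chromen-4-one | O=c1ccoc2c(CC=C(C)C)c(OC)cc(O[Si](C)(C)C(C)(C)C)c12
F10 | step 8 | (2S)-2-{3,4-bis[(tert-butyldimethylsilyl)oxy]phenyl}-5-[(tert-butyldimethylsilyl)oxy]-7-methoxy-8-(3-methylbut-2-en-1-yl)-2,3-dihydro-4H-chromen-4-one | COc1cc(O[Si](C)(C)C(C)(C)C)c2c(c1CC=C(C)C)O[C@H](c1ccc(O[Si](C)(C)C(C)(C)C)c(O[Si](C)(C)C(C)(C)C)c1)CC2=O
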